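**Retrosynthetic overview**
1. 23 ⇒ the two ester C–O bonds: the last steps are senecioylation of the C9 alcohol and tigloylation of the C3 alcohol, kept apart by a TBS ether on O3.
2. C9–O and the trans ring fusion ⇒ Rubottom oxidation of the regiodefined C8–C9 enol silane obtained by Li/NH3 reduction of a Δ9(10)-8-enone.
3. C7–C11 ⇒ new copper-catalysed isopropenylation of the cross-conjugated silyl dienol ether of that enone with an isopropenyl(mesityl)iodonium salt (sets C7).
4. C3–O/C4–CH3 ⇒ hydroboration of a C3=C4 methyl alkene made from the C4 ketone through its enol triflate, with the enone masked as a dithiolane.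
5. No ring is built: ring A and ring B come fused, with the C5 quaternary centre, in commercial (S)-Wieland–Miescher ketone; ring A is elaborated first, then ring B.

Assumption: the ester written /C(C)=C/C is the (E)-2-methylbut-2-enoate (tiglate); the bicyclic core is called decalin and numbered as in eremophilane (ring A = C1–C5 and C10, ring B = C5–C10, methyls on C5 and C4, isopropenyl on C7, ketone at C8), and β means the face that carries the C5 methyl.

**Route**

Step 1
Reactants: 1 (S)-Wieland–Miescher ketone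
Product: 2 5β-methyl-decal-9(10)-en-4-one with a spiro-1,3-dithiolane at C8
Conditions: HSCH2CH2SH, p-TsOH·H2O (cat.), AcOH, rt
Reagents that add atoms: ethane-1,2-dithiol, SCCS
Why: Acid-catalysed thioketalisation is selective for the conjugated C8 carbonyl (the C4 ketone next to the quaternary carbon is hindered) and leaves the C9=C10 double bond in place, so no stereocentre is touched.

Step 2
Reactants: 2 5β-methyl-decal-9(10)-en-4-one 8-dithiolane
Product: 3 5β-methyl-8-spiro(1,3-dithiolane)-decala-3,9(10)-dien-4-yl trifluoromethanesulfonate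
Conditions: LiN(i-Pr)2, THF, −78 °C; PhNTf2, −78 °C to rt
Reagents that add atoms: N-phenylbis(trifluoromethanesulfonimide), O=S(=O)(N(c1ccccc1)S(=O)(=O)C(F)(F)F)C(F)(F)F
Why: Enol triflate formation; the C4 ketone can only enolise toward C3 because C5 is quaternary, and O-sulfonylation of that enolate gives the C3=C4 triflate.

Step 3
Reactants: 3 C3=C4 enol triflate
Product: 4 4,5β-dimethyl-8-spiro(1,3-dithiolane)-decala-3,9(10)-diene
Conditions: MeZnCl, Pd(PPh3)4 (5 mol %), THF, 50 °C
Reagents that add atoms: methylzinc chloride, C[Zn]Cl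
Why: Negishi cross-coupling of the alkenyl triflate under zerovalent palladium catalysis replaces OTf by the C4 methyl group and does not affect the dithiolane.

Step 4
Reactants: 4 4,5β-dimethyl-3,9(10)-diene 8-dithiolane
Product: 6 4β,5β-dimethyl-8-spiro(1,3-dithiolane)-decal-9(10)-en-3α-ol, via alkylborane 5 (not isolated)
Conditions: BH3·THF, THF, 0 °C to rt; then H2O, NaOH, H2O2, 0 °C to rt
Reagents that add atoms: hydrogen peroxide, OO
Why: Hydroboration–oxidation; borane adds syn to the more accessible C3=C4 alkene (C9=C10 lies between two quaternary carbons) from the α face opposite the axial C5 methyl with boron on C3, so H enters C4 on the α face (methyl ends β) and oxidation with retention gives the 3α-alcohol.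

Step 5
Reactants: 6 3α-alcohol
Product: 7 3α-(tert-butyldimethylsilyloxy)-4β,5β-dimethyl-8-spiro(1,3-dithiolane)-decal-9(10)-ene
Conditions: TBSCl, imidazole, DMF, rt
Reagents that add atoms: tert-butyldimethylsilyl chloride, CC(C)(C)[Si](C)(C)Cl
Why: Silylation of the equatorial secondary alcohol protects O3 through the later base, dissolving-metal and first acylation steps.

Step 6
Reactants: 7 TBS ether dithiolane
Product: 8 3α-(tert-butyldimethylsilyloxy)-4β,5β-dimethyl-decal-9(10)-en-8-one
Conditions: MeI, CaCO3, MeCN/H2O (4:1), 50 °C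
Reagents that add atoms: water, O
Why: Alkylative dithiolane hydrolysis (S-methylation, opening to the allyl-stabilised thionium ion, attack of water) returns the conjugated enone under buffered conditions that spare the silyl ether.

Step 7
Reactants: 9 2-(diacetoxyiodo)-1,3,5-trimethylbenzene; 10 tributyl(prop-1-en-2-yl)stannane
Product: 11 mesityl(prop-1-en-2-yl)iodonium trifluoromethanesulfonate
Conditions: TMSOTf (1.05 equiv), CH2Cl2, −30 °C; then 10, −78 to −30 °C; precipitated with cold Et2O/pentane, kept at −20 °C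
Reagents that add atoms: trimethylsilyl trifluoromethanesulfonate, C[Si](C)(C)OS(=O)(=O)C(F)(F)F
Why: Tin-to-iodine exchange; TMSOTf turns the diacetate into an electrophilic acetate triflate of trivalent iodine, which undergoes ipso-destannylation of the alkenylstannane to give the alkenyl(aryl)iodonium triflate.

Step 8
Reactants: 8 Δ9(10)-8-enone; 11 mesityl(prop-1-en-2-yl)iodonium trifluoromethanesulfonate
Product: 13 3α-(tert-butyldimethylsilyloxy)-4β,5β-dimethyl-7α-(prop-1-en-2-yl)-decal-9(10)-en-8-one, via silyl dienol ether 12 (not isolated)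
Conditions: LiN(i-Pr)2, THF, −78 °C; TMSCl; volatiles off, pentane, filtration; then 11 (1.3 equiv), (CuOTf)2·C6H6 (5 mol %), 2,6-di-tert-butylpyridine (10 mol %), CH2Cl2, −40 to 0 °C
Reagents that add atoms: none
Why: Proposed new method: copper-catalysed electrophilic α′-isopropenylation of a cross-conjugated silyl dienol ether; CuOTf is oxidised by 11 to an isopropenyl–copper triflate of trivalent copper with loss of iodomesitylene (the hindered mesityl group is not transferred), the nucleophilic C7 terminus of the 2-silyloxy diene 12 attacks this electrophile on the α face, anti to the axial C5 methyl that shields the β face in a 1,3-relationship, and C–C reductive elimination forms the C7–C11 bond, sets C7 (equatorial isopropenyl) and returns monovalent copper together with TMSOTf; because no base is present the β,γ-unsaturated ketone should be neither epimerised nor conjugated; the closest known reaction type is the copper-catalysed α-arylation and α-vinylation of enol silanes and enamines with diaryl- and alkenyl(aryl)iodonium salts, which has not been shown for an enone α′-position through a 2-silyloxy diene or for a 1-methylvinyl group.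

Step 9
Reactants: 13 7α-isopropenyl enone
Product: 15 3α-(tert-butyldimethylsilyloxy)-4β,5β-dimethyl-7α-(prop-1-en-2-yl)-8-(trimethylsilyloxy)-10αH-decal-8-ene, via lithium enolate 14 (not isolated)
Conditions: Li (2.2 equiv), t-BuOH (1.0 equiv), NH3(l)/THF, −78 °C; NH3 off; TMSCl, Et3N, THF, −78 to 0 °C
Reagents that add atoms: trimethylsilyl chloride, C[Si](C)(C)Cl
Why: Dissolving-metal (Birch-type) enone reduction with reductive silylation; axial protonation at C10 gives the trans ring fusion (10αH), the enolate is formed only between C8 and C9 and is trapped on oxygen, and the isolated isopropenyl alkene is inert to Li/NH3.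

Step 10
Reactants: 15 C8–C9 enol silane
Product: 18 3α-(tert-butyldimethylsilyloxy)-9α-hydroxy-4β,5β-dimethyl-7α-(prop-1-en-2-yl)-10αH-decalin-8-one, via silyloxy epoxide 16 (not isolated), via 9α-silyloxy ketone 17 (not isolated)
Conditions: mCPBA, CH2Cl2, −20 to 0 °C; then citric acid (cat.), MeOH, rt
Reagents that add atoms: 3-chloroperoxybenzoic acid, OOC(=O)c1cccc(Cl)c1
Why: Rubottom oxidation; the electron-rich enol silane is epoxidised much faster than the isopropenyl group and from the α face opposite the axial C5 methyl, and epoxide opening with 1,4-silyl shift followed by methanolysis gives the equatorial 9α-hydroxy ketone.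

Step 11
Reactants: 18 9α-hydroxy ketone; 19 3-methylbut-2-enoyl chloride
Product: 20 3α-(tert-butyldimethylsilyloxy)-9α-(3-methylbut-2-enoyloxy)-4β,5β-dimethyl-7α-(prop-1-en-2-yl)-10αH-decalin-8-one
Conditions: pyridine, DMAP (cat.), CH2Cl2, 0 °C to rt
Reagents that add atoms: none
Why: DMAP-catalysed acylation of the C9 alcohol with the acid chloride under weakly basic conditions installs the senecioate, and C7 and C9 already have their stable equatorial arrangement so they are not at risk.

Step 12
Reactants: 20 9α-senecioate TBS ether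
Product: 21 3α-hydroxy-9α-(3-methylbut-2-enoyloxy)-4β,5β-dimethyl-7α-(prop-1-en-2-yl)-10αH-decalin-8-one
Conditions: HF·pyridine, pyridine, THF, 0 °C to rt
Reagents that add atoms: none
Why: Fluoride-mediated cleavage of the secondary TBS ether with buffered HF·pyridine frees O3 while the ester, the ketone and the isopropenyl group are stable to these conditions.

Step 13
Reactants: 21 3α-alcohol; 22 (E)-2-methylbut-2-enoyl chloride
Product: 23 (3R,4R,5R,7S,9S,10R)-3α-[(E)-2-methylbut-2-enoyloxy]-9α-(3-methylbut-2-enoyloxy)eremophil-11-en-8-one (CNP0375730.3)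
Conditions: pyridine, DMAP (cat.), CH2Cl2, 0 °C to rt
Reagents that add atoms: none
Why: DMAP-catalysed acylation of the equatorial C3 alcohol with tigloyl chloride gives the tiglate with the E geometry retained, which completes the target.

**Compound list**
1 | (S)-Wieland–Miescher ketone, (8aS)-8a-methyl-3,4,8,8a-tetrahydronaphthalene-1,6(2H,7H)-dione (here: 5β-methyl-decal-9(10)-ene-4,8-dione) | O=C1CC[C@]2(C)C(=O)CCCC2=C1 | starting material
2 | 5β-methyl-decal-9(10)-en-4-one with a spiro-1,3-dithiolane at C8 | C1C[C@]2(C)C(=O)CCCC2=CC13SCCS3 | intermediate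
3 | 5β-methyl-8-spiro(1,3-dithiolane)-decala-3,9(10)-dien-4-yl trifluoromethanesulfonate | C1C[C@]2(C)C(OS(=O)(=O)C(F)(F)F)=CCCC2=CC13SCCS3 | intermediate
4 | 4,5β-dimethyl-8-spiro(1,3-dithiolane)-decala-3,9(10)-diene | C1C[C@]2(C)C(C)=CCCC2=CC13SCCS3 | intermediate
5 | [4β,5β-dimethyl-8-spiro(1,3-dithiolane)-decal-9(10)-en-3α-yl]borane (BH2 on C3α, H on C4α) | C1C[C@]2(C)[C@@H](C)[C@H](B)CCC2=CC13SCCS3 | intermediate
6 | 4β,5β-dimethyl-8-spiro(1,3-dithiolane)-decal-9(10)-en-3α-ol | C1C[C@]2(C)[C@@H](C)[C@H](O)CCC2=CC13SCCS3 | intermediate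
7 | 3α-(tert-butyldimethylsilyloxy)-4β,5β-dimethyl-8-spiro(1,3-dithiolane)-decal-9(10)-ene | C1C[C@]2(C)[C@@H](C)[C@H](O[Si](C)(C)C(C)(C)C)CCC2=CC13SCCS3 | intermediate
8 | 3α-(tert-butyldimethylsilyloxy)-4β,5β-dimethyl-decal-9(10)-en-8-one | C1C[C@]2(C)[C@@H](C)[C@H](O[Si](C)(C)C(C)(C)C)CCC2=CC1=O | intermediate
9 | 2-(diacetoxyiodo)-1,3,5-trimethylbenzene, MesI(OAc)2 | CC(=O)OI(OC(C)=O)c1c(C)cc(C)cc1C | starting material
10 | tributyl(prop-1-en-2-yl)stannane | C=C(C)[Sn](CCCC)(CCCC)CCCC | starting material
11 | mesityl(prop-1-en-2-yl)iodonium trifluoromethanesulfonate | C=C(C)[I+]c1c(C)cc(C)cc1C.[O-]S(=O)(=O)C(F)(F)F | intermediate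
12 | 3α-(tert-butyldimethylsilyloxy)-4β,5β-dimethyl-8-(trimethylsilyloxy)-decala-7,9(10)-diene | C[Si](C)(C)OC1=CC[C@]2(C)[C@@H](C)[C@H](O[Si](C)(C)C(C)(C)C)CCC2=C1 | intermediate
13 | 3α-(tert-butyldimethylsilyloxy)-4β,5β-dimethyl-7α-(prop-1-en-2-yl)-decal-9(10)-en-8-one (7βH) | C=C(C)[C@@H]1C[C@]2(C)[C@@H](C)[C@H](O[Si](C)(C)C(C)(C)C)CCC2=CC1=O | intermediate
14 | lithium 3α-(tert-butyldimethylsilyloxy)-4β,5β-dimethyl-7α-(prop-1-en-2-yl)-10αH-decal-8-en-8-olate (trans ring fusion) | C=C(C)[C@@H]1C[C@]2(C)[C@@H](C)[C@H](O[Si](C)(C)C(C)(C)C)CC[C@H]2C=C1[O-].[Li+] | intermediate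
15 | 3α-(tert-butyldimethylsilyloxy)-4β,5β-dimethyl-7α-(prop-1-en-2-yl)-8-(trimethylsilyloxy)-10αH-decal-8-ene | C=C(C)[C@@H]1C[C@]2(C)[C@@H](C)[C@H](O[Si](C)(C)C(C)(C)C)CC[C@H]2C=C1O[Si](C)(C)C | intermediate
16 | 8α,9α-epoxide of 15 (8β-trimethylsilyloxy, 9βH) | C=C(C)[C@@H]1C[C@]2(C)[C@@H](C)[C@H](O[Si](C)(C)C(C)(C)C)CC[C@H]2[C@@H]3O[C@]13O[Si](C)(C)C | intermediate
17 | 3α-(tert-butyldimethylsilyloxy)-9α-(trimethylsilyloxy)-4β,5β-dimethyl-7α-(prop-1-en-2-yl)-10αH-decalin-8-one | C=C(C)[C@@H]1C[C@]2(C)[C@@H](C)[C@H](O[Si](C)(C)C(C)(C)C)CC[C@H]2[C@H](O[Si](C)(C)C)C1=O | intermediate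
18 | 3α-(tert-butyldimethylsilyloxy)-9α-hydroxy-4β,5β-dimethyl-7α-(prop-1-en-2-yl)-10αH-decalin-8-one | C=C(C)[C@@H]1C[C@]2(C)[C@@H](C)[C@H](O[Si](C)(C)C(C)(C)C)CC[C@H]2[C@H](O)C1=O | intermediate
19 | 3-methylbut-2-enoyl chloride (senecioyl chloride) | CC(C)=CC(=O)Cl | starting material
20 | 3α-(tert-butyldimethylsilyloxy)-9α-(3-methylbut-2-enoyloxy)-4β,5β-dimethyl-7α-(prop-1-en-2-yl)-10αH-decalin-8-one | C=C(C)[C@@H]1C[C@]2(C)[C@@H](C)[C@H](O[Si](C)(C)C(C)(C)C)CC[C@H]2[C@H](OC(=O)C=C(C)C)C1=O | intermediate
21 | 3α-hydroxy-9α-(3-methylbut-2-enoyloxy)-4β,5β-dimethyl-7α-(prop-1-en-2-yl)-10αH-decalin-8-one | C=C(C)[C@@H]1C[C@]2(C)[C@@H](C)[C@H](O)CC[C@H]2[C@H](OC(=O)C=C(C)C)C1=O | intermediate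
22 | (E)-2-methylbut-2-enoyl chloride (tigloyl chloride) | C/C=C(\C)C(=O)Cl | starting material
23 | (3R,4R,5R,7S,9S,10R)-3α-[(E)-2-methylbut-2-enoyloxy]-9α-(3-methylbut-2-enoyloxy)eremophil-11-en-8-one, CNP0375730.3 | C=C(C)[C@@H]1C[C@]2(C)[C@@H](C)[C@H](OC(=O)/C(C)=C/C)CC[C@H]2[C@H](OC(=O)C=C(C)C)C1=O | target

**Step count and risks**

Total step count: 13 (12 on the main line plus 1 for reagent 11). Longest linear sequence: 12 steps (1 to 23 through steps 1–6 and 8–13).

Step 8 is the most likely to fail. The coupling is new, and it also depends on salt 11 surviving long enough: a 1-methylvinyl iodonium salt can lose iodomesitylene or eliminate to propyne. The fallback uses known chemistry, sets out from 8 and comes back at 13. Enone 8 is deprotonated at C7 with LiN(i-Pr)2 in THF at −78 °C and the α′-enolate is added to acetone (aldol addition, attack on the α face) to give 3α-(tert-butyldimethylsilyloxy)-7α-(2-hydroxypropan-2-yl)-4β,5β-dimethyl-decal-9(10)-en-8-one F1. Dehydration of the tertiary alcohol with SOCl2 and pyridine at 0 °C (E2 loss of a methyl hydrogen) then gives 13, which is separated by chromatography from the conjugated isopropylidene isomer.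

Step 4 is the second risk. Borane may also attack the C9=C10 alkene or be held at sulfur, and the facial selectivity rests on one axial methyl group. The fallback sets out from 2 and comes back at 7, and builds the C3–O/C4–CH3 pair without any alkene hydroboration. Ketone 2 is treated with LiN(i-Pr)2 and then 2-(phenylsulfonyl)-3-phenyloxaziridine at −78 °C (enolate hydroxylation on the α face) to give 3α-hydroxy-5β-methyl-8-spiro(1,3-dithiolane)-decal-9(10)-en-4-one F2. Silylation with TBSCl and imidazole gives its 3α-tert-butyldimethylsilyl ether F3. Wittig methylenation with Ph3P=CH2 in toluene at 80 °C gives 3α-(tert-butyldimethylsilyloxy)-5β-methyl-4-methylene-8-spiro(1,3-dithiolane)-decal-9(10)-ene F4. Diimide (TsNHNH2, NaOAc, aqueous DME, reflux) reduces only the exocyclic alkene, from the α face, and gives the 4β-methyl compound 7.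

Step 9 is the third risk. Enolate 14 can scramble toward the acidic C7–H while ammonia is removed, and enol silane 15 is easily hydrolysed on isolation. The fallback sets out from 13 and comes back at 18 without the enol silane. Enolate 14 is generated as in step 9 and, once ammonia has been removed, is oxidised directly in THF at −78 °C with 2-(phenylsulfonyl)-3-phenyloxaziridine (enolate hydroxylation from the α face), then quenched with NH4Cl to give 18 in one operation; this makes no new compound F0.

Further compounds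
F1 | step 8 | 3α-(tert-butyldimethylsilyloxy)-7α-(2-hydroxypropan-2-yl)-4β,5β-dimethyl-decal-9(10)-en-8-one | CC(C)(O)[C@@H]1C[C@]2(C)[C@@H](C)[C@H](O[Si](C)(C)C(C)(C)C)CCC2=CC1=O
F2 | step 4 | 3α-hydroxy-5β-methyl-8-spiro(1,3-dithiolane)-decal-9(10)-en-4-one | C1C[C@]2(C)C(=O)[C@H](O)CCC2=CC13SCCS3
F3 | step 4 | 3α-(tert-butyldimethylsilyloxy)-5β-methyl-8-spiro(1,3-dithiolane)-decal-9(10)-en-4-one | C1C[C@]2(C)C(=O)[C@H](O[Si](C)(C)C(C)(C)C)CCC2=CC13SCCS3
F4 | step 4 | 3α-(tert-butyldimethylsilyloxy)-5β-methyl-4-methylene-8-spiro(1,3-dithiolane)-decal-9(10)-ene | C1C[C@]2(C)C(=C)[C@H](O[Si](C)(C)C(C)(C)C)CCC2=CC13SCCS3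
F0 | step 9 | none | none
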